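## Retrosynthetic overview

1. Late stage: the (Z)-p-coumarate comes from Suzuki–Miyaura coupling on a (Z)-3-iodoacrylate of the 19-alcohol; C-19 comes from an axial ester, the C-4 methyl from enolate methylation, C-8=C-17 from Wittig methylenation of an 8-ketone, and the side chain from conjugate isoprenylation of a 9-methylidene-8-ketone.
2. Key disconnection: ring B is opened at its two opposite bonds C-5–C-10 and C-7–C-8, a [3+3] bicyclisation of an acyclic chain in which C-8–C-9–C-10 is a 3-methylalk-2-enoyl chloride (electrophilic at C-10 and C-8) and C-5–C-6–C-7 is a γ-substituted allylsilane (nucleophilic at C-5, then at C-7).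
3. Enabling feature: C-8 is sp2 in the target (exocyclic C-8=C-17, the equivalent of a ketone) and the quaternary, methyl-bearing ring-fusion carbon C-10 stands β to it, while the ring-fusion CH C-5 and the CH2 C-7 flank C-6; since C-5–C-10 is the bond shared by rings A and B, forming it closes ring A (C-1 to C-5 and C-10) and the C-7–C-8 bond then closes ring B.
4. Ring order and stereocontrol: ring A, then ring B, in one flask; a single stereocentre (C-4, from copper-catalysed allylic alkylation) controls C-5 and C-10, C-9 is set by equilibration next to the 8-ketone, and C-4 is made quaternary afterwards.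

Key step: step 7

Remark (assumption on the chemistry): the target as drawn is (4R,5S,9R,10S) in labdane numbering, that is the ent-labdane series with the oxygenated C-19 axial and syn to the C-10 methyl; labdane numbering is used in the text below.

## Route

Step 1
Reactants: 1 methyl (E)-4-bromobut-2-enoate; 2 2-(3-bromopropyl)-2-methyl-1,3-dioxolane
Product: 4 methyl (2S)-2-ethenyl-5-(2-methyl-1,3-dioxolan-2-yl)pentanoate, via Grignard reagent 3 (not isolated)
Conditions: 2, Mg, Et2O; then 1, CuBr·SMe2 (cat.), Taniaphos (cat., enantiomer chosen for the 2S product), CH2Cl2, −75 °C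
Reagents that add atoms: none
Why: Copper-catalysed asymmetric allylic alkylation (SN2′) of the 4-bromocrotonate by the alkyl Grignard reagent should give the α-branched β,γ-unsaturated ester, the chiral diphosphine–copper complex setting the only stereocentre (C-4) that later directs the ring fusion.

Step 2
Reactants: 4 methyl (2S)-2-ethenyl-5-(2-methyl-1,3-dioxolan-2-yl)pentanoate; 5 trimethyl(prop-2-enyl)silane
Product: 6 methyl (2S,3E)-2-[3-(2-methyl-1,3-dioxolan-2-yl)propyl]-5-(trimethylsilyl)pent-3-enoate
Conditions: second-generation Grubbs catalyst (cat.), excess 5, CH2Cl2, 40 °C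
Reagents that add atoms: none
Why: Olefin cross-metathesis of the monosubstituted alkene with an excess of the unhindered allylsilane should give the γ-substituted allylsilane mainly as the E isomer without touching C-4, and any Z isomer can be carried on because both converge in step 7.

Step 3
Reactants: 6 methyl (2S,3E)-2-[3-(2-methyl-1,3-dioxolan-2-yl)propyl]-5-(trimethylsilyl)pent-3-enoate
Product: 7 methyl (2S,3E)-2-(4-oxopentyl)-5-(trimethylsilyl)pent-3-enoate
Conditions: pyridinium p-toluenesulfonate (cat.), acetone/H2O, 50 °C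
Reagents that add atoms: water, O
Why: Mildly acid-catalysed ketal hydrolysis should unmask the methyl ketone while the allylsilane and the β,γ-unsaturated ester, which need stronger acid or base to react, survive.

Step 4
Reactants: 7 methyl (2S,3E)-2-(4-oxopentyl)-5-(trimethylsilyl)pent-3-enoate; 8 prop-2-enyl 2-(diethoxyphosphoryl)acetate
Product: 9 8-methyl 1-prop-2-enyl (2E,7S)-3-methyl-7-[(E)-3-(trimethylsilyl)prop-1-enyl]oct-2-enedioate
Conditions: NaH (slightly less than 8), THF, 0 to 45 °C
Reagents that add atoms: none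
Why: Horner–Wadsworth–Emmons olefination of the methyl ketone with the weakly basic phosphonate anion should give the 3-methyl-2-enoate (E major, the Z isomer is equally usable) without enolising the less acidic C-4 position.

Step 5
Reactants: 9 8-methyl 1-prop-2-enyl (2E,7S)-3-methyl-7-[(E)-3-(trimethylsilyl)prop-1-enyl]oct-2-enedioate
Product: 10 (2E,7S)-8-methoxy-3-methyl-8-oxo-7-[(E)-3-(trimethylsilyl)prop-1-enyl]oct-2-enoic acid
Conditions: Pd(PPh3)4 (cat.), morpholine, THF, 20 °C
Reagents that add atoms: none
Why: Palladium-catalysed allyl transfer to morpholine (Tsuji–Trost deallylation) should cleave only the allyl ester under neutral conditions, leaving the methyl ester, the allylsilane and C-4 untouched.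

Step 6
Reactants: 10 (2E,7S)-8-methoxy-3-methyl-8-oxo-7-[(E)-3-(trimethylsilyl)prop-1-enyl]oct-2-enoic acid
Product: 11 (2E,7S)-8-methoxy-3-methyl-8-oxo-7-[(E)-3-(trimethylsilyl)prop-1-enyl]oct-2-enoyl chloride
Conditions: 1-chloro-N,N,2-trimethylprop-1-en-1-amine, CH2Cl2, 0 to 20 °C
Reagents that add atoms: 1-chloro-N,N,2-trimethylprop-1-en-1-amine, CC(C)=C(Cl)N(C)C
Why: The α-chloroenamine should convert the acid into the acid chloride under neutral conditions free of HCl, so that the acid-labile allylsilane is not protodesilylated.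

Step 7
Reactants: 11 (2E,7S)-8-methoxy-3-methyl-8-oxo-7-[(E)-3-(trimethylsilyl)prop-1-enyl]oct-2-enoyl chloride
Product: 14 methyl (1S,4aS,8aR)-4a-methyl-6-oxo-1,2,3,4,4a,5,6,8a-octahydronaphthalene-1-carboxylate, via monocyclic vinylketene 12 (not isolated), via 6-chloro ketone 13 (not isolated)
Conditions: AlCl3 (2.5 equiv), CH2Cl2 (0.005 M), −78 to −20 °C; aq. NaHCO3; crude, DBU, CH2Cl2, 20 °C
Reagents that add atoms: none
Why: Proposed new method: AlCl3 ionises 11 to a 3,3-dialkyl α,β-unsaturated acylium ion whose β-carbon C-10 is attacked by the γ-carbon C-5 of the allylsilane (anti-SE2′, Hosomi–Sakurai conjugate allylation) with loss of Me3SiCl, which closes ring A in a 6-exo-trig chair and leaves vinylketene 12; the AlCl3-bound ketene carbon C-8 is then attacked by the terminal vinyl carbon C-7 (Darzens–Nenitzescu-type alkene acylation, 6-endo-trig with respect to the vinyl group), closing ring B as the 6-chloro ketone 13, from which DBU removes HCl. The closest known reactions are the TiCl4-promoted conjugate allylation of enones and α,β-unsaturated acyl cyanides by allylsilanes, the intramolecular allylsilane cyclisation onto alkylidene 1,3-dicarbonyl compounds, the Lewis-acid acylation of alkenes by acid chlorides, and the one-pot alkylation–acylation of arenes with 3-methylbut-2-enoyl chloride; their merger on one tethered allyl unit as a [3+3] bicyclisation is, to current knowledge, without precedent. C-5 is set by the C-4 stereocentre through the chair in which the Lewis-acid-bound CO2Me group and the developing vinyl group are both equatorial (H-4 and H-5 anti); C-10 is set in the same transition state, in which the acylium geometry can equilibrate (C-9–C-10 has β-cation/ketene single-bond character) and the arrangement with the C-10 methyl axial and the acyl terminus turned towards H-5, away from the allylsilane arm, should be lowest, giving H-5 anti to the C-10 methyl and hence the trans-decalin after the second closure. The step needs 1,4- rather than 1,2-attack on the acylium ion, secured by the six- against eight-membered ring, and C-7 rather than C-6 attack on the ketene, secured by the secondary against primary cation and the six- against five-membered ring; high dilution suppresses intermolecular acylation, and both geometrical isomers of 11 converge because C-6, C-7 and C-9 lose their geometry.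

Step 8
Reactants: 14 methyl (1S,4aS,8aR)-4a-methyl-6-oxo-1,2,3,4,4a,5,6,8a-octahydronaphthalene-1-carboxylate
Product: 17 methyl (1S,4aR,8aR)-4a-methyl-5-methylidene-6-oxo-1,2,3,4,4a,5,6,8a-octahydronaphthalene-1-carboxylate, via Mannich base 15 (not isolated), via ammonium iodide 16 (not isolated)
Conditions: LiN(iPr)2, THF, −78 °C; dimethyl(methylidene)ammonium iodide, −78 to 20 °C; MeI, CH2Cl2; aq. NaHCO3
Reagents that add atoms: dimethyl(methylidene)ammonium iodide, C=[N+](C)C.[I-]
Why: Kinetic deprotonation of the enone can occur only at the α′-carbon C-9 because C-7 is vinylic, so aminomethylation and elimination of the quaternised Mannich base (Eschenmoser methylenation) should place the exocyclic methylene regiospecifically at C-9.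

Step 9
Reactants: 18 2-chlorobuta-1,3-diene; 19 chloro[(trimethylsilyl)methyl]magnesium
Product: 20 trimethyl(2-methylidenebut-3-enyl)silane
Conditions: NiCl2(Ph2PCH2CH2CH2PPh2) (cat.), Et2O, reflux
Reagents that add atoms: none
Why: Kumada cross-coupling of the vinylic chloride with the silylmethyl Grignard reagent is the established way to this 2-substituted allylsilane.

Step 10
Reactants: 17 methyl (1S,4aR,8aR)-4a-methyl-5-methylidene-6-oxo-1,2,3,4,4a,5,6,8a-octahydronaphthalene-1-carboxylate; 20 trimethyl(2-methylidenebut-3-enyl)silane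
Product: 21 methyl 4a-methyl-5-(3-methylidenepent-4-enyl)-6-oxo-1,2,3,4,4a,5,6,8a-octahydronaphthalene-1-carboxylate (C-1, C-4a and C-8a as in 17; epimers at the side-chain carbon C-9)
Conditions: TiCl4, CH2Cl2, −78 °C; aq. NaHCO3
Reagents that add atoms: none
Why: In this Hosomi–Sakurai conjugate allylation the γ-CH2 of the allylsilane should add to the unhindered exocyclic methylene carbon C-11 of the TiCl4-activated dienone rather than to the ring carbon C-6, with transposition of the double bond, which builds the complete 3-methylidenepent-4-enyl side chain in one step and leaves C-9 as an epimer mixture that is corrected in step 11.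

Step 11
Reactants: 21 methyl 4a-methyl-5-(3-methylidenepent-4-enyl)-6-oxo-1,2,3,4,4a,5,6,8a-octahydronaphthalene-1-carboxylate
Product: 22 methyl (1S,4aR,5S,8aR)-4a-methyl-5-(3-methylidenepent-4-enyl)-6-oxodecahydronaphthalene-1-carboxylate
Conditions: [(Ph3P)CuH]6 (0.35 equiv), PhMe, 20 °C; aq. NH4Cl; then NaOMe (cat.), MeOH, 20 °C
Reagents that add atoms: none
Why: The phosphine copper hydride should reduce only the conjugated C-6=C-7 bond by 1,4-hydride transfer and leave the isolated diene alone, and methoxide then equilibrates C-9 to the equatorial side-chain epimer (cis to the angular methyl), so that C-9 is set under thermodynamic control.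

Step 12
Reactants: 22 methyl (1S,4aR,5S,8aR)-4a-methyl-5-(3-methylidenepent-4-enyl)-6-oxodecahydronaphthalene-1-carboxylate
Product: 23 methyl (1S,4aR,5R,8aR)-4a-methyl-6-methylidene-5-(3-methylidenepent-4-enyl)decahydronaphthalene-1-carboxylate
Conditions: Ph3PCH3Br, KOtBu, PhMe, 20 to 70 °C
Reagents that add atoms: methyltriphenylphosphonium bromide, C[P+](c1ccccc1)(c1ccccc1)c1ccccc1.[Br-]
Why: Wittig methylenation of the hindered 8-ketone should convert C-8 into the exocyclic C-8=C-17 alkene, while C-9 stays in its equatorial, thermodynamically preferred configuration under the basic conditions.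

Step 13
Reactants: 23 methyl (1S,4aR,5R,8aR)-4a-methyl-6-methylidene-5-(3-methylidenepent-4-enyl)decahydronaphthalene-1-carboxylate
Product: 24 methyl (1R,4aS,5R,8aS)-1,4a-dimethyl-6-methylidene-5-(3-methylidenepent-4-enyl)decahydronaphthalene-1-carboxylate
Conditions: LiN(iPr)2, THF/DMPU, −78 to 0 °C; MeI
Reagents that add atoms: iodomethane, CI
Why: Alkylation of the exocyclic ester enolate should occur from the equatorial direction, the face opposite the axial C-10 methyl, so that the new methyl becomes equatorial and the ester axial, which sets the quaternary C-4 with C-19 syn to the C-10 methyl.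

Step 14
Reactants: 24 methyl (1R,4aS,5R,8aS)-1,4a-dimethyl-6-methylidene-5-(3-methylidenepent-4-enyl)decahydronaphthalene-1-carboxylate
Product: 25 [(1R,4aS,5R,8aS)-1,4a-dimethyl-6-methylidene-5-(3-methylidenepent-4-enyl)decahydronaphthalen-1-yl]methanol
Conditions: LiAlH4, Et2O, 0 °C
Reagents that add atoms: none
Why: Hydride reduction of the axial ester should give the neopentyl primary alcohol without affecting the unactivated alkenes or any stereocentre.

Step 15
Reactants: 25 [(1R,4aS,5R,8aS)-1,4a-dimethyl-6-methylidene-5-(3-methylidenepent-4-enyl)decahydronaphthalen-1-yl]methanol; 26 (Z)-3-iodoprop-2-enoic acid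
Product: 27 [(1R,4aS,5R,8aS)-1,4a-dimethyl-6-methylidene-5-(3-methylidenepent-4-enyl)decahydronaphthalen-1-yl]methyl (Z)-3-iodoprop-2-enoate
Conditions: DCC, DMAP (cat.), CH2Cl2, 0 °C
Reagents that add atoms: none
Why: Steglich esterification at 0 °C should acylate the primary alcohol while the (Z)-iodoacrylate geometry is kept.

Step 16
Reactants: 27 [(1R,4aS,5R,8aS)-1,4a-dimethyl-6-methylidene-5-(3-methylidenepent-4-enyl)decahydronaphthalen-1-yl]methyl (Z)-3-iodoprop-2-enoate; 28 (4-hydroxyphenyl)boronic acid
Product: 29 [(1R,4aS,5R,8aS)-1,4a-dimethyl-6-methylidene-5-(3-methylidenepent-4-enyl)decahydronaphthalen-1-yl]methyl (Z)-3-(4-hydroxyphenyl)prop-2-enoate (target)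
Conditions: Pd(PPh3)4 (cat.), K2CO3, THF/H2O, 20 °C
Reagents that add atoms: none
Why: Suzuki–Miyaura coupling of a (Z)-β-iodoacrylate should proceed with retention of alkene geometry at room temperature and tolerates the free phenol, so the (Z)-p-coumarate is installed without a protecting group.

## Compound list

1 | methyl (E)-4-bromobut-2-enoate | COC(=O)/C=C/CBr | starting material
2 | 2-(3-bromopropyl)-2-methyl-1,3-dioxolane | CC1(CCCBr)OCCO1 | starting material
3 | bromo[3-(2-methyl-1,3-dioxolan-2-yl)propyl]magnesium | CC1(CCC[Mg]Br)OCCO1 | intermediate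
4 | methyl (2S)-2-ethenyl-5-(2-methyl-1,3-dioxolan-2-yl)pentanoate | COC(=O)[C@H](C=C)CCCC1(C)OCCO1 | intermediate
5 | trimethyl(prop-2-enyl)silane | C=CC[Si](C)(C)C | starting material
6 | methyl (2S,3E)-2-[3-(2-methyl-1,3-dioxolan-2-yl)propyl]-5-(trimethylsilyl)pent-3-enoate | COC(=O)[C@H](/C=C/C[Si](C)(C)C)CCCC1(C)OCCO1 | intermediate
7 | methyl (2S,3E)-2-(4-oxopentyl)-5-(trimethylsilyl)pent-3-enoate | COC(=O)[C@H](/C=C/C[Si](C)(C)C)CCCC(C)=O | intermediate
8 | prop-2-enyl 2-(diethoxyphosphoryl)acetate | C=CCOC(=O)CP(=O)(OCC)OCC | starting material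
9 | 8-methyl 1-prop-2-enyl (2E,7S)-3-methyl-7-[(E)-3-(trimethylsilyl)prop-1-enyl]oct-2-enedioate | COC(=O)[C@H](/C=C/C[Si](C)(C)C)CCC/C(C)=C/C(=O)OCC=C | intermediate
10 | (2E,7S)-8-methoxy-3-methyl-8-oxo-7-[(E)-3-(trimethylsilyl)prop-1-enyl]oct-2-enoic acid | COC(=O)[C@H](/C=C/C[Si](C)(C)C)CCC/C(C)=C/C(=O)O | intermediate
11 | (2E,7S)-8-methoxy-3-methyl-8-oxo-7-[(E)-3-(trimethylsilyl)prop-1-enyl]oct-2-enoyl chloride | COC(=O)[C@H](/C=C/C[Si](C)(C)C)CCC/C(C)=C/C(=O)Cl | intermediate
12 | methyl (1S,2R,3R)-2-ethenyl-3-methyl-3-(2-oxoethenyl)cyclohexane-1-carboxylate (vinylketene; ester and vinyl trans, vinyl and ketene arm trans) | C=C[C@@H]1[C@@H](C(=O)OC)CCC[C@@]1(C)C=C=O | intermediate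
13 | methyl 8-chloro-4a-methyl-6-oxodecahydronaphthalene-1-carboxylate (trans-fused, C-1, C-4a and C-8a as in 14, both epimers at the chlorine-bearing carbon) | C1C(=O)CC(Cl)[C@@H]2[C@@H](C(=O)OC)CCC[C@@]12C | intermediate
14 | methyl (1S,4aS,8aR)-4a-methyl-6-oxo-1,2,3,4,4a,5,6,8a-octahydronaphthalene-1-carboxylate (trans-fused enone, ester equatorial) | C1C(=O)C=C[C@@H]2[C@@H](C(=O)OC)CCC[C@@]12C | intermediate
15 | methyl 5-[(dimethylamino)methyl]-4a-methyl-6-oxo-1,2,3,4,4a,5,6,8a-octahydronaphthalene-1-carboxylate (ring stereocentres as in 14, epimers at C-5) | CN(C)CC1C(=O)C=C[C@@H]2[C@@H](C(=O)OC)CCC[C@@]12C | intermediate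
16 | [1-(methoxycarbonyl)-4a-methyl-6-oxo-1,2,3,4,4a,5,6,8a-octahydronaphthalen-5-yl]methyl(trimethyl)ammonium iodide (ring stereocentres as in 14) | C[N+](C)(C)CC1C(=O)C=C[C@@H]2[C@@H](C(=O)OC)CCC[C@@]12C.[I-] | intermediate
17 | methyl (1S,4aR,8aR)-4a-methyl-5-methylidene-6-oxo-1,2,3,4,4a,5,6,8a-octahydronaphthalene-1-carboxylate | C=C1C(=O)C=C[C@@H]2[C@@H](C(=O)OC)CCC[C@@]12C | intermediate
18 | 2-chlorobuta-1,3-diene | C=CC(Cl)=C | starting material
19 | chloro[(trimethylsilyl)methyl]magnesium | C[Si](C)(C)C[Mg]Cl | starting material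
20 | trimethyl(2-methylidenebut-3-enyl)silane | C=CC(=C)C[Si](C)(C)C | intermediate
21 | methyl 4a-methyl-5-(3-methylidenepent-4-enyl)-6-oxo-1,2,3,4,4a,5,6,8a-octahydronaphthalene-1-carboxylate (ring stereocentres as in 17, epimers at C-5) | C=CC(=C)CCC1C(=O)C=C[C@@H]2[C@@H](C(=O)OC)CCC[C@@]12C | intermediate
22 | methyl (1S,4aR,5S,8aR)-4a-methyl-5-(3-methylidenepent-4-enyl)-6-oxodecahydronaphthalene-1-carboxylate | C=CC(=C)CC[C@@H]1C(=O)CC[C@@H]2[C@@H](C(=O)OC)CCC[C@@]12C | intermediate
23 | methyl (1S,4aR,5R,8aR)-4a-methyl-6-methylidene-5-(3-methylidenepent-4-enyl)decahydronaphthalene-1-carboxylate | C=CC(=C)CC[C@@H]1C(=C)CC[C@@H]2[C@@H](C(=O)OC)CCC[C@@]12C | intermediate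
24 | methyl (1R,4aS,5R,8aS)-1,4a-dimethyl-6-methylidene-5-(3-methylidenepent-4-enyl)decahydronaphthalene-1-carboxylate | C=CC(=C)CC[C@@H]1C(=C)CC[C@@H]2[C@](C)(C(=O)OC)CCC[C@@]12C | intermediate
25 | [(1R,4aS,5R,8aS)-1,4a-dimethyl-6-methylidene-5-(3-methylidenepent-4-enyl)decahydronaphthalen-1-yl]methanol | C=CC(=C)CC[C@@H]1C(=C)CC[C@@H]2[C@](C)(CO)CCC[C@@]12C | intermediate
26 | (Z)-3-iodoprop-2-enoic acid | OC(=O)/C=C\I | starting material
27 | [(1R,4aS,5R,8aS)-1,4a-dimethyl-6-methylidene-5-(3-methylidenepent-4-enyl)decahydronaphthalen-1-yl]methyl (Z)-3-iodoprop-2-enoate | C=CC(=C)CC[C@@H]1C(=C)CC[C@@H]2[C@](C)(COC(=O)/C=C\I)CCC[C@@]12C | intermediate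
28 | (4-hydroxyphenyl)boronic acid | OB(O)c1ccc(O)cc1 | starting material
29 | [(1R,4aS,5R,8aS)-1,4a-dimethyl-6-methylidene-5-(3-methylidenepent-4-enyl)decahydronaphthalen-1-yl]methyl (Z)-3-(4-hydroxyphenyl)prop-2-enoate | C=CC(=C)CC[C@@H]1C(=C)CC[C@@H]2[C@](C)(COC(=O)/C=C\c3ccc(O)cc3)CCC[C@@]12C | target

## Step count and risks

Total: 16 steps. Longest linear sequence: 15 steps (steps 1 to 8 and 10 to 16); step 9 prepares allylsilane 20 in a one-step branch.

Steps most likely to fail:

Step 7 (proposed method). The acylium ion may be consumed by intermolecular acylation or by protodesilylation of the allylsilane before the conjugate allylation takes place, the ring-fusion selectivity at C-10 may be low, or the vinylketene may dimerise instead of acylating the vinyl group. The fallback makes the two bonds one after the other by known reactions and sets out from ketone 7. Knoevenagel condensation with Meldrum's acid (TiCl4, pyridine, THF) gives the alkylidene Meldrum's acid F1. Intramolecular Hosomi–Sakurai addition of the allylsilane to this doubly activated acceptor (TiCl4, CH2Cl2, −78 °C) closes ring A and forms C-5–C-10, giving the cyclohexyl Meldrum's acid F2, in which the bulky dioxanedione ring is expected to sit equatorial. Heating in wet DMF opens F2 with loss of acetone and CO2 to the acetic acid F3, and 1-chloro-N,N,2-trimethylprop-1-en-1-amine gives the acid chloride F4. SnCl4-mediated acylation of the vinyl group followed by DBU forms C-7–C-8 and comes back to the route at enone 14.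

Step 10. The reactive 9-methylidene dienone or the diene product may oligomerise under TiCl4, or the allylsilane may add at the ring carbon C-6. The fallback sets out from dienone 17 and builds the diene last. TiCl4-mediated conjugate propargylation with tributyl(propa-1,2-dienyl)stannane gives the 9-(but-3-ynyl) enone F5. Conjugate reduction with [(Ph3P)CuH]6 and equilibration with NaOMe give the saturated ketone F6, and Wittig methylenation gives the enyne ester F7. Enyne cross-metathesis with ethene (second-generation Grubbs catalyst, CH2Cl2) turns the terminal alkyne into the 2-substituted buta-1,3-diene and comes back to the route at ester 23.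

Step 16. The iodoacrylate or the product cinnamate may isomerise from Z to E under palladium and base, or the ester may be hydrolysed. The fallback sets out from alcohol 25 and forms the Z alkene by olefination. Esterification with 2-(diphenoxyphosphoryl)acetic acid (DCC, DMAP) gives the diaryl phosphonoacetate F8. A Z-selective Horner–Wadsworth–Emmons reaction with 4-(tert-butyldimethylsilyloxy)benzaldehyde (NaH, THF, −78 °C) gives the silyl-protected (Z)-cinnamate F9. Bu4NF buffered with AcOH (THF, 0 °C) removes the silyl group and comes back to the route at the target 29.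

Further compounds
F1 | step 7 | methyl (2S,3E)-2-[4-(2,2-dimethyl-4,6-dioxo-1,3-dioxan-5-ylidene)pentyl]-5-(trimethylsilyl)pent-3-enoate | COC(=O)[C@H](/C=C/C[Si](C)(C)C)CCCC(C)=C1C(=O)OC(C)(C)OC1=O
F2 | step 7 | methyl 3-(2,2-dimethyl-4,6-dioxo-1,3-dioxan-5-yl)-2-ethenyl-3-methylcyclohexane-1-carboxylate (ring stereocentres as in 12) | C=C[C@@H]1[C@@H](C(=O)OC)CCC[C@@]1(C)C2C(=O)OC(C)(C)OC2=O
F3 | step 7 | 2-[2-ethenyl-3-(methoxycarbonyl)-1-methylcyclohexyl]acetic acid (ring stereocentres as in 12) | C=C[C@@H]1[C@@H](C(=O)OC)CCC[C@@]1(C)CC(=O)O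
F4 | step 7 | methyl 3-(2-chloro-2-oxoethyl)-2-ethenyl-3-methylcyclohexane-1-carboxylate (ring stereocentres as in 12) | C=C[C@@H]1[C@@H](C(=O)OC)CCC[C@@]1(C)CC(=O)Cl
F5 | step 10 | methyl 5-(but-3-ynyl)-4a-methyl-6-oxo-1,2,3,4,4a,5,6,8a-octahydronaphthalene-1-carboxylate (ring stereocentres as in 17, epimers at C-5) | C#CCCC1C(=O)C=C[C@@H]2[C@@H](C(=O)OC)CCC[C@@]12C
F6 | step 10 | methyl 5-(but-3-ynyl)-4a-methyl-6-oxodecahydronaphthalene-1-carboxylate (stereocentres as in 22) | C#CCC[C@@H]1C(=O)CC[C@@H]2[C@@H](C(=O)OC)CCC[C@@]12C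
F7 | step 10 | methyl 5-(but-3-ynyl)-4a-methyl-6-methylidenedecahydronaphthalene-1-carboxylate (stereocentres as in 23) | C#CCC[C@@H]1C(=C)CC[C@@H]2[C@@H](C(=O)OC)CCC[C@@]12C
F8 | step 16 | [(1R,4aS,5R,8aS)-1,4a-dimethyl-6-methylidene-5-(3-methylidenepent-4-enyl)decahydronaphthalen-1-yl]methyl 2-(diphenoxyphosphoryl)acetate | C=CC(=C)CC[C@@H]1C(=C)CC[C@@H]2[C@](C)(COC(=O)CP(=O)(Oc3ccccc3)Oc3ccccc3)CCC[C@@]12C
F9 | step 16 | [(1R,4aS,5R,8aS)-1,4a-dimethyl-6-methylidene-5-(3-methylidenepent-4-enyl)decahydronaphthalen-1-yl]methyl (Z)-3-[4-(tert-butyldimethylsilyloxy)phenyl]prop-2-enoate | C=CC(=C)CC[C@@H]1C(=C)CC[C@@H]2[C@](C)(COC(=O)/C=C\c3ccc(O[Si](C)(C)C(C)(C)C)cc3)CCC[C@@]12C
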